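Count the partner.

| flask | starting material | partner | protic impurity | temperature | remark | time |
|---|---|---|---|---|---|---|
| dawn | 0.80 M | 0.72 M | 0.80 M | −10 °C | run made earlier |  |
| noon | 0.80 M | 2.9 M | 0.80 M | 23 °C | run made earlier |  |
| dusk | 1.6 M | 1.44 M | 0.80 M | −10 °C | run made earlier |  |
| north | 0.80 M | 1.44 M | 0.800 M | 5 °C |  | 5.0 h |
| north-west | 0.80 M | 1.44 M | 0.800 M | 35 °C |  | 5.0 h |
| north-east | 0.80 M | 1.44 M | 0.800 M | −25 °C |  | 5.0 h |

| run | time / h | target / % |
|---|---|---|
| dawn | 1.00 | 0 |
| dawn | 3.00 | 0.1 |
| dawn | 6.00 | 1.4 |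
| dawn | 8.00 | 1.8 |
| dawn | 12.0 | 3.7 |
| noon | 0.200 | 9.5 |
| noon | 0.333 | 18.3 |
| noon | 0.667 | 32.0 |
| noon | 1.33 | 44.2 |
| noon | 2.50 | 50.6 |
| dusk | 1.00 | 0 |
| dusk | 3.00 | 0.9 |
| dusk | 6.00 | 2.3 |
| dusk | 8.00 | 3.5 |
| dusk | 12.0 | 4.9 |

(standard deviation of a reading: 0.3 percentage points)

- the flask with the highest amount of target, in percent of the starting material charged ("all alike" if they lie within 1.5 percentage points) (north / north-west / north-east / all alike)
- final target, as a percentage of the starting material charged, in north
- final target, as a percentage of the starting material charged, in north-west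
- final target, as a percentage of the starting material charged, in north-east

1. Fastest rung: noon. Let y be target and take noon's last reading as its plateau. The fraction left, 1 − y/plateau, then halves in 0.431 h, far shorter than the 5.0 h asked.

2. Middle rung: the asked time. North-west runs hotter than noon, so I expect it on its plateau by 5.0 h. North runs colder than noon, so I expect it still climbing, with less target than north-west.

3. Slowest rung: the cold runs. Dawn reads 0% at 1.00 h, a lag. Its later pace needs 132 h to reach noon's plateau, much longer than 5.0 h. North-east is colder than dawn, so I expect it below dawn's 1.4% at 6.00 h.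

4. Height of the plateau. Noon holds 3.62 partner per starting material, yet its last reading is 50.6%. That gives 14.0%: call it the partner yield η, moles of target per mole of partner charged. So at that reading 86.0% of noon's partner has not become target.

5. My reckoning. North-west holds 1.80 partner per starting material. At noon's η that gives 25.1% of target, and north-west has the most.

The forecast says north-west, with 19% in north, 0.1% in north-east and 33% in north-west, above my figure, holding that “Less partner lowers the plateau”.

The flasks give 20.3% in north, 0.0304% in north-east and 67.1% in north-west, the highest.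

    starting material → intermediate (k = 8.01 × 10⁻⁵ s⁻¹, Ea = 91.0 kJ mol⁻¹)
    partner + intermediate → target (k = 5.72 × 10⁻⁵ L mol⁻¹ s⁻¹, Ea = 64.0 kJ mol⁻¹)
    2 partner → homo product (k = 1.76 × 10⁻⁵ L mol⁻¹ s⁻¹, Ea = 60.0 kJ mol⁻¹)
    starting material + target → side product (k = 6.40 × 10⁻⁵ L mol⁻¹ s⁻¹, Ea = 77.0 kJ mol⁻¹)
    starting material + protic impurity → quenched substrate (k = 6.16 × 10⁻⁵ L mol⁻¹ s⁻¹, Ea = 67.0 kJ mol⁻¹)
    target ⇌ isomer of the product (K = 0.612, k = 1.22 × 10⁻⁵ s⁻¹, Ea = 86.0 kJ mol⁻¹, ΔH = −39.0 kJ mol⁻¹)
    (constants at 5 °C)

North-west's η is 37.3%, above noon's 14.0%, so my 25.1% fell short. In north-west, partner's use for target over its use for homo product was 0.44 at 0.0424 h and 1.2 at 5.00 h. A neighbour of north-west, charged with 0.58 M of partner, or 0.725 equiv, ends with an η of 64.9%, with 47.1% target, 28.7% intermediate and 0.73% of its partner left.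

The runs were generated by integration from invented constants.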